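Numbering: benzofuran O1, C2, C3, C3a, C4–C7, C7a (ring A = benzo ring, ring B = furan). Ring C = 3,5-dioxygenated phenyl on C3 (C1'–C6'), ring D = seven-membered ketone, ring E = aryl on C2, ring F = aryl on the stereocentre.
Enabling feature: ring D is the five-carbon bay C4–C3a–C3–C1'–C2' of a 3-arylbenzofuran spanned by the two-carbon unit O=C–CH(ring F), which is an aryl ketene. C4 and C2' face each other but cannot bond directly (a strained cyclopenta-fused benzofuran would result). Ring C is locally symmetric, so its two ortho C–H bonds are equivalent.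
Key disconnection: C4–C(=O) and C2'–CH are cut together, giving 4-bromo-2,3-diarylbenzofuran 8 and ketene 11 (from acid chloride 10). The forward step is an asymmetric palladium-catalysed [5+2] annulation that closes ring D and sets the only stereocentre.
8 goes back to 4-bromo-3-iodobenzofuran 6 (Suzuki–Miyaura coupling at C3), 6 to the o-alkynylaryl benzyl ether 5 (iodocyclisation, ring B), and 5 to bromo-iodoarene 3 (Sonogashira coupling).
Order of ring formation: ring B (step 4), then ring D (step 8). Rings A, C, E and F are bought, and the five benzyl ethers leave last by neutral hydrogenolysis.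

Key step: step 8

Precedent does not show which antipode of the binaphthyl phosphine in step 8 leads to the (S)-ketone. Both antipodes are available, and the choice is fixed by a test run.

Step 1
Reactants: 1 5-bromobenzene-1,3-diol
Product: 2 1,3-bis(benzyloxy)-5-bromobenzene
Conditions: BnBr, K2CO3, DMF, 60 °C
Reagents that add atoms: benzyl bromide BrCc1ccccc1
Why: Williamson ether synthesis on both phenols; benzyl survives every later step and leaves at the end under neutral conditions that spare the enolisable stereocentre.

Step 2
Reactants: 2 1,3-bis(benzyloxy)-5-bromobenzene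
Product: 3 1,5-bis(benzyloxy)-3-bromo-2-iodobenzene
Conditions: NIS, TFA (cat.), MeCN, rt
Reagents that add atoms: N-iodosuccinimide O=C1CCC(=O)N1I
Why: Electrophilic aromatic iodination should go to the position next to bromine (para to one benzyloxy group, ortho to the other), because the site between the two benzyloxy groups is more crowded.

Step 3
Reactants: 3 1,5-bis(benzyloxy)-3-bromo-2-iodobenzene; 4 1-(benzyloxy)-4-ethynylbenzene
Product: 5 1,5-bis(benzyloxy)-3-bromo-2-{[4-(benzyloxy)phenyl]ethynyl}benzene
Conditions: PdCl2(PPh3)2, CuI, Et3N, THF, 50 °C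
Reagents that add atoms: none
Why: Sonogashira coupling is chemoselective for the C–I bond, which undergoes oxidative addition much faster than the neighbouring C–Br bond.

Step 4
Reactants: 5 1,5-bis(benzyloxy)-3-bromo-2-{[4-(benzyloxy)phenyl]ethynyl}benzene
Product: 6 6-(benzyloxy)-2-[4-(benzyloxy)phenyl]-4-bromo-3-iodo-1-benzofuran
Conditions: I2, CH2Cl2, rt
Reagents that add atoms: iodine II
Why: Electrophilic iodocyclisation (5-endo-dig attack of the ortho ether oxygen on the iodonium-activated alkyne, then SN2 debenzylation of the oxonium ion by iodide) builds ring B and leaves C3–I and C4–Br as two handles of graded reactivity.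

Step 5
Reactants: 2 1,3-bis(benzyloxy)-5-bromobenzene
Product: 7 2-[3,5-bis(benzyloxy)phenyl]-4,4,5,5-tetramethyl-1,3,2-dioxaborolane
Conditions: B2pin2, PdCl2(dppf), KOAc, dioxane, 90 °C
Reagents that add atoms: bis(pinacolato)diboron CC1(C)OB(OC1(C)C)B1OC(C)(C)C(C)(C)O1
Why: Miyaura borylation of an unhindered aryl bromide, which tolerates benzyl ethers.

Step 6
Reactants: 6 6-(benzyloxy)-2-[4-(benzyloxy)phenyl]-4-bromo-3-iodo-1-benzofuran; 7 2-[3,5-bis(benzyloxy)phenyl]-4,4,5,5-tetramethyl-1,3,2-dioxaborolane
Product: 8 6-(benzyloxy)-2-[4-(benzyloxy)phenyl]-3-[3,5-bis(benzyloxy)phenyl]-4-bromo-1-benzofuran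
Conditions: Pd(PPh3)4, K2CO3, dioxane/H2O, 70 °C
Reagents that add atoms: none
Why: Suzuki–Miyaura coupling should take place at C3–I in preference to C4–Br, and the bromide of the product is shielded by the new peri ring C, which holds back a second coupling.

Step 7
Reactants: 9 [4-(benzyloxy)phenyl]acetic acid
Product: 10 [4-(benzyloxy)phenyl]acetyl chloride
Conditions: (COCl)2, DMF (cat.), CH2Cl2, 0 °C to rt
Reagents that add atoms: oxalyl chloride ClC(=O)C(=O)Cl
Why: Standard acid chloride formation through the catalytic chloroiminium (Vilsmeier-type) species; the crude chloride is used at once.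

Step 8
Reactants: 8 6-(benzyloxy)-2-[4-(benzyloxy)phenyl]-3-[3,5-bis(benzyloxy)phenyl]-4-bromo-1-benzofuran; 10 [4-(benzyloxy)phenyl]acetyl chloride
Product: 12 (S)-penta-O-benzylhopeafuran (ring D ketone; C4–C(=O)–CH(ring F)–C2'; all five phenols as benzyl ethers), via aryl ketene 11 (not isolated)
Conditions: Pd(OAc)2 (10 mol %), 2-(dicyclohexylphosphino)-2'-(dimethylamino)-1,1'-binaphthyl (20 mol %, the enantiomer that delivers the (S)-ketone), iPr2NEt (4 equiv), 4 Å MS, toluene, 70 °C; 10 (2 equiv) in toluene added by syringe pump over 12 h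
Reagents that add atoms: none
Why: Proposed new method: iPr2NEt turns the slowly added chloride 10 into aryl ketene 11, zerovalent palladium inserts into the C4–Br bond of 8, the C4 aryl group migrates to the sp carbon of 11 (bond C4–C=O) to give a divalent palladium enolate without beta-hydrogen, this electrophilic centre metalates the facing C2'–H bond of ring C with loss of HBr to the amine, and C–C reductive elimination makes the bond C2'–CH and returns zerovalent palladium. The closest known reaction types are the palladium-catalysed [5+2] annulation of 1-halo-8-arylnaphthalenes with alkynes (same eight-membered palladacycle), the insertion of ketenes into aryl–rhodium and aryl–palladium bonds, the amine-buffered coupling of a palladium enolate with an arene C–H bond in the oxindole synthesis from alpha-chloroacetanilides, and the capture of ketenes made in situ by chiral palladium intermediates. Ring D, the only ring closed, forms by reductive elimination from the eight-membered palladacycle Pd–CH–C(=O)–C4–C3a–C3–C1'–C2', a formal [5+2] annulation. The single stereocentre is set in that reductive elimination: the two C-bound enolate epimers interconvert through the O-bound form, and the chiral binaphthyl monophosphine decides which one couples faster (Curtin–Hammett control), as in asymmetric alpha-arylations that give tertiary centres under weakly basic conditions. The step needs insertion before C–H cleavage, so that the carbonyl carbon ends on C4 and not on C2', which is secured by the electrophilic central carbon of the ketene, by the carboxylate-poor bromide-bound aryl complex that metalates slowly, and by the strain that forbids a direct C4–C2' closure; site selectivity is given because only the two equivalent ortho C–H bonds of ring C are within reach. The weak amine base, the moderate temperature and an alpha C–H bond that lies close to the carbonyl plane of the folded ring D should protect the new centre from enolisation.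

Step 9
Reactants: 12 (S)-penta-O-benzylhopeafuran
Product: 13 hopeafuran, (S)-configured at the ring D methine carbon
Conditions: H2 (1 atm), Pd/C, EtOAc/MeOH, rt
Reagents that add atoms: none
Why: Catalytic hydrogenolysis cleaves all five benzylic C–O bonds under neutral conditions, so the alpha-stereocentre sees neither acid nor base, while the hindered aryl ketone and the tetrasubstituted benzofuran double bond should react more slowly.

Compound list
1 | 5-bromobenzene-1,3-diol | Oc1cc(O)cc(Br)c1 | starting material
2 | 1,3-bis(benzyloxy)-5-bromobenzene | Brc1cc(OCc2ccccc2)cc(OCc2ccccc2)c1 | intermediate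
3 | 1,5-bis(benzyloxy)-3-bromo-2-iodobenzene | Brc1cc(OCc2ccccc2)cc(OCc2ccccc2)c1I | intermediate
4 | 1-(benzyloxy)-4-ethynylbenzene | C#Cc1ccc(OCc2ccccc2)cc1 | starting material
5 | 1,5-bis(benzyloxy)-3-bromo-2-{[4-(benzyloxy)phenyl]ethynyl}benzene | Brc1cc(OCc2ccccc2)cc(OCc2ccccc2)c1C#Cc1ccc(OCc2ccccc2)cc1 | intermediate
6 | 6-(benzyloxy)-2-[4-(benzyloxy)phenyl]-4-bromo-3-iodo-1-benzofuran | Brc1cc(OCc2ccccc2)cc2oc(-c3ccc(OCc4ccccc4)cc3)c(I)c12 | intermediate
7 | 2-[3,5-bis(benzyloxy)phenyl]-4,4,5,5-tetramethyl-1,3,2-dioxaborolane | CC1(C)OB(OC1(C)C)c1cc(OCc2ccccc2)cc(OCc2ccccc2)c1 | intermediate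
8 | 6-(benzyloxy)-2-[4-(benzyloxy)phenyl]-3-[3,5-bis(benzyloxy)phenyl]-4-bromo-1-benzofuran | Brc1cc(OCc2ccccc2)cc2oc(-c3ccc(OCc4ccccc4)cc3)c(-c3cc(OCc4ccccc4)cc(OCc4ccccc4)c3)c12 | intermediate
9 | [4-(benzyloxy)phenyl]acetic acid | OC(=O)Cc1ccc(OCc2ccccc2)cc1 | starting material
10 | [4-(benzyloxy)phenyl]acetyl chloride | O=C(Cl)Cc1ccc(OCc2ccccc2)cc1 | intermediate
11 | [4-(benzyloxy)phenyl]ketene (not isolated) | O=C=Cc1ccc(OCc2ccccc2)cc1 | intermediate
12 | (S)-penta-O-benzylhopeafuran | O=C1c2cc(OCc3ccccc3)cc3oc(-c4ccc(OCc5ccccc5)cc4)c(c23)-c2cc(OCc3ccccc3)cc(OCc3ccccc3)c2[C@@H]1c1ccc(OCc2ccccc2)cc1 | intermediate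
13 | hopeafuran, (S) | O=C1c2cc(O)cc3oc(-c4ccc(O)cc4)c(c23)-c2cc(O)cc(O)c2[C@@H]1c1ccc(O)cc1 | target

Total step count: 9. Longest linear sequence: 7 (steps 1, 2, 3, 4, 6, 8, 9).

Steps most likely to fail

1. Step 8.
- **What may go wrong:**
  - The ketene may be lost by dimerisation or by reaction with zerovalent palladium before it inserts.
  - The ammonium salt may protonate the palladium enolate.
  - C–H cleavage ahead of insertion (an aryl-to-aryl shift of palladium) would turn the two-carbon bridge round.
  - Facial selectivity in the reductive elimination may be poor, or the amine may erode the configuration.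
- **Fallback (known chemistry, from 8 and 10 back to 12):**
  - Bromine–lithium exchange on 8 (n-BuLi, THF, −78 °C) gives the aryllithium F1, and ZnCl2 turns it into the arylzinc chloride F2.
  - Negishi acylation with 10 (Pd(PPh3)4, THF) gives the benzyl ketone F3.
  - Regitz diazo transfer (4-acetamidobenzenesulfonyl azide, DBU, MeCN) gives the alpha-diazoketone F4.
  - Rh2(OAc)4 in CH2Cl2 closes ring D by aromatic substitution of the carbenoid at C2' and gives the racemic ketone F5.
  - KN(SiMe3)2 and Me3SiCl convert it into the trimethylsilyl enol ether F6.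
  - Catalytic enantioselective protonation (BINOL-derived N-triflyl thiophosphoramide, phenol, toluene), known for silyl enol ethers of 2-aryl cyclic ketones, returns 12.
  - Material of low enantiomeric purity from step 8 can enter this sequence at the enol ether stage.

2. Step 6.
- **What may go wrong:** oxidative addition and transmetalation at the crowded C3–I bond (between ring E and the peri bromine) may be slow, which leads to protodeiodination or to loss of the iodide over bromide preference.
- **Fallback (reversed polarity, from 6 and 2 back to 8):**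
  - Selective iodine–magnesium exchange on 6 (iPrMgCl·LiCl, THF, −40 °C) gives the 3-magnesiated benzofuran F7.
  - ZnCl2 gives the 3-zincated benzofuran F8.
  - Negishi coupling with the unhindered bromide 2 (Pd2(dba)3, SPhos, THF, 50 °C) gives 8. Step 5 is then not needed.

3. Step 9.
- **What may go wrong:** the aryl ketone may be over-reduced, or cleavage at the crowded C3' ether may stay incomplete and force long exposure to the catalyst.
- **Fallback (from 12 directly to 13):** the reductive cleavage is replaced by Lewis-acid ether cleavage with a cation scavenger (BCl3, pentamethylbenzene, CH2Cl2, −78 °C). The short contact at low temperature limits enolisation. No new compound arises on this way (F0).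

Further compounds
F1 | step 8 | 4-lithio derivative of 8 (aryllithium) | [Li]c1cc(OCc2ccccc2)cc2oc(-c3ccc(OCc4ccccc4)cc3)c(-c3cc(OCc4ccccc4)cc(OCc4ccccc4)c3)c12
F2 | step 8 | arylzinc chloride (C4–ZnCl) | Cl[Zn]c1cc(OCc2ccccc2)cc2oc(-c3ccc(OCc4ccccc4)cc3)c(-c3cc(OCc4ccccc4)cc(OCc4ccccc4)c3)c12
F3 | step 8 | 1-(benzofuran-4-yl)-2-[4-(benzyloxy)phenyl]ethan-1-one derived from 8 (benzyl ketone) | O=C(Cc1ccc(OCc2ccccc2)cc1)c1cc(OCc2ccccc2)cc2oc(-c3ccc(OCc4ccccc4)cc3)c(-c3cc(OCc4ccccc4)cc(OCc4ccccc4)c3)c12
F4 | step 8 | alpha-diazoketone of F3 | O=C(C(=[N+]=[N-])c1ccc(OCc2ccccc2)cc1)c1cc(OCc2ccccc2)cc2oc(-c3ccc(OCc4ccccc4)cc3)c(-c3cc(OCc4ccccc4)cc(OCc4ccccc4)c3)c12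
F5 | step 8 | racemic penta-O-benzylhopeafuran | O=C1c2cc(OCc3ccccc3)cc3oc(-c4ccc(OCc5ccccc5)cc4)c(c23)-c2cc(OCc3ccccc3)cc(OCc3ccccc3)c2C1c1ccc(OCc2ccccc2)cc1
F6 | step 8 | trimethylsilyl enol ether of F5 | C[Si](C)(C)OC1=C(c2ccc(OCc3ccccc3)cc2)c2c(OCc3ccccc3)cc(OCc3ccccc3)cc2-c2c(-c3ccc(OCc4ccccc4)cc3)oc3cc(OCc4ccccc4)cc1c23
F7 | step 6 | 3-(chloromagnesio) derivative of 6 | Cl[Mg]c1c(-c2ccc(OCc3ccccc3)cc2)oc2cc(OCc3ccccc3)cc(Br)c12
F8 | step 6 | 3-(chlorozincio) derivative of 6 | Cl[Zn]c1c(-c2ccc(OCc3ccccc3)cc2)oc2cc(OCc3ccccc3)cc(Br)c12
F0 | step 9 | none | none
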